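**Retrosynthetic overview**

1. Target ⇒ fluoride deprotection of a silyl ether/2-(trimethylsilyl)ethyl ester; the (13Z)-enoate comes from Negishi coupling of a C12 alkylzinc with a (Z)-3-iodobut-2-enoate; the benzoate comes from acylation of C18–OH.
2. Rings A and B are formed in one operation (A first, then B) from an acyclic epoxy-diene by a Cp2TiCl-catalysed radical bicyclisation. It makes C4–C5 and C9–C10, sets C4, C5, C9 and C10, and leaves the C8=C17 methylene.
3. Enabling feature: quaternary C4 of ring A carries the oxygenated methylene C18. C4, C18 and O18 are written as a 2,2-disubstituted oxirane, so reductive opening puts a radical on C4 facing C5 of the C5=C10/C8=C9 1,5-diene that maps onto rings A and B. The C6 carbinol, allylic to C5, is the only pre-set stereocentre.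
4. Epoxy-diene ⇐ methyl ketone (Wacker, then sulfonium ylide) ⇐ (6S)-allylic alcohol (CBS reduction of the enone) ⇐ alkenyl iodide + β,γ-unsaturated aldehyde (Nozaki–Hiyama–Kishi); both trisubstituted alkenes come from Negishi carboalumination.

Key step: step 12

Remark: the decalin compounds are named on the labdane skeleton. C1–C10 form the trans-decalin (ring A = C1–C5, C10; ring B = C5–C10). C4 carries C18 (α, CH2O) and C19 (β, CH3), C10 carries C20 (β, CH3), C8 carries the exocyclic C17, and C9 carries the side chain C11–C16. "13,14,15,16-Tetranor" means the side chain ends at C12. Hept-1-en-6-yne is taken as purchasable; otherwise it is one step from 5-bromopent-1-ene and lithium acetylide.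

**Route**

Step 1
Reactants: 1 hept-1-en-6-yne
Product: 3 (1E)-1-iodo-2-methylhepta-1,6-diene, via alkenylalane 2 (not isolated)
Conditions: Me3Al (2.0 equiv), Cp2ZrCl2 (0.25 equiv), CH2Cl2, 0 °C to rt; then I2, THF, −30 to 0 °C
Reagents that add atoms: trimethylaluminium C[Al](C)C; iodine II
Why: Negishi carboalumination adds CH3 and Al syn across the terminal alkyne (methyl on the internal carbon) much faster than it touches the monosubstituted alkene, and iodinolysis of the C–Al bond with retention fixes the (E)-trisubstituted alkenyl iodide.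

Step 2
Reactants: 4 tert-butyl(but-3-yn-1-yloxy)dimethylsilane
Product: 7 (3E)-6-(tert-butyldimethylsilyloxy)-4-methylhex-3-en-1-ol, via alkenylalane 5 (not isolated), via lithium alkenylalanate 6 (not isolated)
Conditions: Me3Al (2.0 equiv), Cp2ZrCl2 (0.25 equiv), CH2Cl2, rt; volatiles removed; n-BuLi, hexane/THF, −78 to 0 °C; oxirane (3 equiv), 0 °C to rt; aq. HCl work-up
Reagents that add atoms: trimethylaluminium C[Al](C)C; oxirane C1CO1
Why: The same syn-carboalumination sets the (E)-trisubstituted alkene, and the lithium alkenylalanate opens oxirane with retention of alkene geometry to give the homoallylic alcohol, the silyl ether being stable to Me3Al at room temperature.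

Step 3
Reactants: 7 (3E)-6-(tert-butyldimethylsilyloxy)-4-methylhex-3-en-1-ol
Product: 8 tert-butyl{[(3E)-6-chloro-3-methylhex-3-en-1-yl]oxy}dimethylsilane
Conditions: PPh3, N-chlorosuccinimide, CH2Cl2, 0 °C to rt
Reagents that add atoms: N-chlorosuccinimide O=C1CCC(=O)N1Cl
Why: Appel-type chlorination turns the primary alcohol into a primary chloride that should be inert to the later chromium, oxidation, ylide and radical steps and serves as the coupling handle at the end.

Step 4
Reactants: 8 tert-butyl{[(3E)-6-chloro-3-methylhex-3-en-1-yl]oxy}dimethylsilane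
Product: 9 (3E)-6-chloro-3-methylhex-3-en-1-ol
Conditions: camphorsulfonic acid (10 mol %), MeOH, 0 °C to rt
Reagents that add atoms: none
Why: Acid-catalysed methanolysis removes the primary silyl ether without affecting the alkyl chloride or the trisubstituted alkene.

Step 5
Reactants: 9 (3E)-6-chloro-3-methylhex-3-en-1-ol
Product: 10 (3E)-6-chloro-3-methylhex-3-enal
Conditions: Dess–Martin periodinane, NaHCO3, CH2Cl2, 0 °C; used crude at once
Reagents that add atoms: none
Why: Buffered Dess–Martin oxidation gives the β,γ-unsaturated aldehyde under non-basic conditions, so the alkene should not move into conjugation.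

Step 6
Reactants: 3 (1E)-1-iodo-2-methylhepta-1,6-diene; 10 (3E)-6-chloro-3-methylhex-3-enal
Product: 11 rac-(3E,7E)-1-chloro-4,8-dimethyltrideca-3,7,12-trien-6-ol
Conditions: CrCl2 (4 equiv), NiCl2 (2 mol %), DMSO, rt
Reagents that add atoms: none
Why: Nozaki–Hiyama–Kishi coupling adds the alkenyl group to the aldehyde with retention of alkene geometry under neutral conditions that neither enolise the aldehyde nor touch the alkyl chloride; the carbinol centre forms racemic and is erased in step 7.

Step 7
Reactants: 11 rac-(3E,7E)-1-chloro-4,8-dimethyltrideca-3,7,12-trien-6-ol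
Product: 12 (3E,7E)-1-chloro-4,8-dimethyltrideca-3,7,12-trien-6-one
Conditions: Dess–Martin periodinane, NaHCO3, CH2Cl2, 0 °C to rt
Reagents that add atoms: none
Why: Dess–Martin oxidation of the allylic alcohol gives the enone without base, so neither alkene should isomerise.

Step 8
Reactants: 12 (3E,7E)-1-chloro-4,8-dimethyltrideca-3,7,12-trien-6-one
Product: 13 (3E,6S,7E)-1-chloro-4,8-dimethyltrideca-3,7,12-trien-6-ol
Conditions: (R)-1-methyl-3,3-diphenyltetrahydro-1H,3H-pyrrolo[1,2-c][1,3,2]oxazaborole ((R)-Me-CBS, 0.5 equiv), catecholborane (1.8 equiv), toluene, −78 °C; MeOH, then aqueous work-up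
Reagents that add atoms: none
Why: Corey–Bakshi–Shibata reduction, in which the oxazaborolidine binds the ketone with the alkenyl group as the large and the CH2 group as the small substituent, so the (R)-catalyst should deliver hydride to the face that gives the (6S)-alcohol, and catecholborane at −78 °C does not hydroborate the alkenes.

Step 9
Reactants: 13 (3E,6S,7E)-1-chloro-4,8-dimethyltrideca-3,7,12-trien-6-ol
Product: 14 tert-butyl{[(3E,6S,7E)-1-chloro-4,8-dimethyltrideca-3,7,12-trien-6-yl]oxy}dimethylsilane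
Conditions: TBSCl, imidazole, DMF, rt
Reagents that add atoms: tert-butyldimethylsilyl chloride CC(C)(C)[Si](C)(C)Cl
Why: Standard silylation of the secondary allylic alcohol; the silyl ether is the stereocontrol element of step 12 and should last until the final fluoride treatment.

Step 10
Reactants: 14 tert-butyl{[(3E,6S,7E)-1-chloro-4,8-dimethyltrideca-3,7,12-trien-6-yl]oxy}dimethylsilane
Product: 15 (6E,8S,10E)-8-(tert-butyldimethylsilyloxy)-13-chloro-6,10-dimethyltrideca-6,10-dien-2-one
Conditions: PdCl2 (10 mol %), CuCl (1 equiv, reoxidised), O2 (1 atm), DMF/H2O (7:1), rt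
Reagents that add atoms: water O
Why: Tsuji–Wacker oxidation is selective for the monosubstituted terminal alkene (Markovnikov hydroxypalladation) and should leave both trisubstituted alkenes untouched.

Step 11
Reactants: 15 (6E,8S,10E)-8-(tert-butyldimethylsilyloxy)-13-chloro-6,10-dimethyltrideca-6,10-dien-2-one
Product: 16 2-[(4E,6S,8E)-6-(tert-butyldimethylsilyloxy)-11-chloro-4,8-dimethylundeca-4,8-dien-1-yl]-2-methyloxirane (both epimers at the oxirane carbon)
Conditions: trimethylsulfonium iodide, n-BuLi, THF, −10 °C; then 15, −10 °C to rt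
Reagents that add atoms: trimethylsulfonium iodide C[S+](C)C.[I-]
Why: Corey–Chaykovsky methylenation of the ketone closes the 2,2-disubstituted oxirane; the epimer mixture at the new centre does not matter because that carbon becomes a planar radical in step 12.

Step 12
Reactants: 16 2-[(4E,6S,8E)-6-(tert-butyldimethylsilyloxy)-11-chloro-4,8-dimethylundeca-4,8-dien-1-yl]-2-methyloxirane
Product: 18 (4R,5R,6S,9S,10R)-6-(tert-butyldimethylsilyloxy)-12-chloro-13,14,15,16-tetranorlabd-8(17)-en-18-ol, via trimethylsilyl ether 17 (not isolated)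
Conditions: Cp2TiCl2 (20 mol %), Mn dust (8 equiv), Me3SiCl (4 equiv), 2,4,6-collidine (7 equiv), THF (0.02 M), rt; then K2CO3, MeOH, rt
Reagents that add atoms: none
Why: Electron transfer from Cp2TiCl opens the oxirane regioselectively to the tertiary C4 radical (C18 becomes a titanium alkoxide), which adds 6-endo-trig to C5 of the C5=C10 alkene (ring A, the C4–C5 bond); the tertiary C10 radical then adds 6-endo-trig to C9 of the C8=C9 alkene (ring B), and the tertiary C8 radical is captured by a second Cp2TiCl and loses a C17 methyl hydrogen to give the exocyclic C8=C17 alkene. The closest known reaction type is the titanocene-catalysed radical cyclisation of epoxypolyprenes, which ends in exocyclic alkenes in the same way, and 2,2-disubstituted oxiranes are known to open to the tertiary radical. At C4 the bulky CH2OTiCp2Cl group should take the pseudo-equatorial site of the chair transition state, leaving CH3 axial (C19 β, C18 α). At C5 the (6S)-silyloxy centre chooses the alkene face: allylic 1,3-strain with the C20 methyl holds C6–H in the alkene plane, and the radical is expected to enter past the smaller oxygen substituent and anti to the branched C7 chain, the folding that also places the silyloxy group equatorial in ring B and avoids a 1,3-diaxial contact with C20. At C10 and C9 the (E)-geometry of both alkenes and chair–chair folding should give the trans ring fusion (10β-CH3, 5α-H) and the equatorial side chain (9α-H). The step needs 6-endo over 5-exo closure (secured by the fully substituted C10 and C8 termini), no further cyclisation of the last radical (secured by the saturated chloroethyl chain) and exocyclic termination (the C17 hydrogens are the least hindered).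

Step 13
Reactants: 18 (4R,5R,6S,9S,10R)-6-(tert-butyldimethylsilyloxy)-12-chloro-13,14,15,16-tetranorlabd-8(17)-en-18-ol
Product: 19 (4R,5R,6S,9S,10R)-6-(tert-butyldimethylsilyloxy)-12-chloro-13,14,15,16-tetranorlabd-8(17)-en-18-yl benzoate
Conditions: BzCl, pyridine, 4-(dimethylamino)pyridine (10 mol %), CH2Cl2, 0 °C to rt
Reagents that add atoms: benzoyl chloride O=C(Cl)c1ccccc1
Why: Nucleophile-catalysed acylation of the only free hydroxyl, the primary neopentyl C18–OH.

Step 14
Reactants: 19 (4R,5R,6S,9S,10R)-6-(tert-butyldimethylsilyloxy)-12-chloro-13,14,15,16-tetranorlabd-8(17)-en-18-yl benzoate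
Product: 20 (4R,5R,6S,9S,10R)-6-(tert-butyldimethylsilyloxy)-12-iodo-13,14,15,16-tetranorlabd-8(17)-en-18-yl benzoate
Conditions: NaI (10 equiv), butan-2-one, 80 °C
Reagents that add atoms: sodium iodide [Na+].[I-]
Why: Finkelstein exchange converts the unhindered primary chloride into the iodide needed for zinc insertion, with benzoate, silyl ether and exocyclic alkene inert.

Step 15
Reactants: 21 but-2-ynoic acid
Product: 22 (2Z)-3-iodobut-2-enoic acid
Conditions: NaI, AcOH, 115 °C
Reagents that add atoms: sodium iodide [Na+].[I-]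
Why: Anti-hydroiodination (conjugate addition of iodide, then protonation) should give the (Z)-β-iodo acid with iodine cis to the carboxyl group.

Step 16
Reactants: 22 (2Z)-3-iodobut-2-enoic acid
Product: 23 2-(trimethylsilyl)ethyl (2Z)-3-iodobut-2-enoate
Conditions: 2-(trimethylsilyl)ethanol, N,N'-dicyclohexylcarbodiimide, 4-(dimethylamino)pyridine (10 mol %), CH2Cl2, 0 °C to rt
Reagents that add atoms: 2-(trimethylsilyl)ethanol C[Si](C)(C)CCO
Why: Steglich esterification installs a fluoride-labile ester under mild conditions that should not isomerise the (Z)-iodoalkene.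

Step 17
Reactants: 20 (4R,5R,6S,9S,10R)-6-(tert-butyldimethylsilyloxy)-12-iodo-13,14,15,16-tetranorlabd-8(17)-en-18-yl benzoate; 23 2-(trimethylsilyl)ethyl (2Z)-3-iodobut-2-enoate
Product: 25 2-(trimethylsilyl)ethyl (13Z)-18-(benzoyloxy)-6α-(tert-butyldimethylsilyloxy)labda-8(17),13-dien-15-oate, via alkylzinc iodide 24 (not isolated)
Conditions: Zn dust (activated with BrCH2CH2Br and Me3SiCl), LiCl, THF, 40 °C; then 23, Pd(PPh3)4 (5 mol %), THF, rt
Reagents that add atoms: none
Why: Zinc insertion into the primary C–I bond gives an alkylzinc iodide that tolerates the benzoate, and Negishi coupling with the (Z)-alkenyl iodide proceeds with retention, which sets the (13Z)-enoate with the C12 chain cis to the ester.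

Step 18
Reactants: 25 2-(trimethylsilyl)ethyl (13Z)-18-(benzoyloxy)-6α-(tert-butyldimethylsilyloxy)labda-8(17),13-dien-15-oate
Product: 26 (13Z)-18-(benzoyloxy)-6α-hydroxylabda-8(17),13-dien-15-oic acid (CNP0304840.1)
Conditions: tetrabutylammonium fluoride (4 equiv), AcOH (4 equiv), THF, rt to 40 °C
Reagents that add atoms: none
Why: Fluoride cleaves the secondary silyl ether and fragments the 2-(trimethylsilyl)ethyl ester to the acid, ethylene and Me3SiF in one operation, while the buffered medium should leave the benzoate in place.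

**Compound list**

1 | hept-1-en-6-yne | C#CCCCC=C | starting material
2 | dimethyl[(1E)-2-methylhepta-1,6-dien-1-yl]alane | C=CCCC/C(C)=C/[Al](C)C | intermediate
3 | (1E)-1-iodo-2-methylhepta-1,6-diene | C=CCCC/C(C)=C/I | intermediate
4 | tert-butyl(but-3-yn-1-yloxy)dimethylsilane | C#CCCO[Si](C)(C)C(C)(C)C | starting material
5 | [(1E)-4-(tert-butyldimethylsilyloxy)-2-methylbut-1-en-1-yl]dimethylalane | C[Al](C)/C=C(\C)CCO[Si](C)(C)C(C)(C)C | intermediate
6 | lithium butyl[(1E)-4-(tert-butyldimethylsilyloxy)-2-methylbut-1-en-1-yl]dimethylalanate | [Li+].CCCC[Al-](C)(C)/C=C(\C)CCO[Si](C)(C)C(C)(C)C | intermediate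
7 | (3E)-6-(tert-butyldimethylsilyloxy)-4-methylhex-3-en-1-ol | OCC/C=C(\C)CCO[Si](C)(C)C(C)(C)C | intermediate
8 | tert-butyl{[(3E)-6-chloro-3-methylhex-3-en-1-yl]oxy}dimethylsilane | ClCC/C=C(\C)CCO[Si](C)(C)C(C)(C)C | intermediate
9 | (3E)-6-chloro-3-methylhex-3-en-1-ol | OCC/C(C)=C/CCCl | intermediate
10 | (3E)-6-chloro-3-methylhex-3-enal | O=CC/C(C)=C/CCCl | intermediate
11 | rac-(3E,7E)-1-chloro-4,8-dimethyltrideca-3,7,12-trien-6-ol | C=CCCC/C(C)=C/C(O)C/C(C)=C/CCCl | intermediate
12 | (3E,7E)-1-chloro-4,8-dimethyltrideca-3,7,12-trien-6-one | C=CCCC/C(C)=C/C(=O)C/C(C)=C/CCCl | intermediate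
13 | (3E,6S,7E)-1-chloro-4,8-dimethyltrideca-3,7,12-trien-6-ol | C=CCCC/C(C)=C/[C@@H](O)C/C(C)=C/CCCl | intermediate
14 | tert-butyl{[(3E,6S,7E)-1-chloro-4,8-dimethyltrideca-3,7,12-trien-6-yl]oxy}dimethylsilane | C=CCCC/C(C)=C/[C@@H](O[Si](C)(C)C(C)(C)C)C/C(C)=C/CCCl | intermediate
15 | (6E,8S,10E)-8-(tert-butyldimethylsilyloxy)-13-chloro-6,10-dimethyltrideca-6,10-dien-2-one | CC(=O)CCC/C(C)=C/[C@@H](O[Si](C)(C)C(C)(C)C)C/C(C)=C/CCCl | intermediate
16 | 2-[(4E,6S,8E)-6-(tert-butyldimethylsilyloxy)-11-chloro-4,8-dimethylundeca-4,8-dien-1-yl]-2-methyloxirane (both epimers at the oxirane carbon) | CC1(CCC/C(C)=C/[C@@H](O[Si](C)(C)C(C)(C)C)C/C(C)=C/CCCl)CO1 | intermediate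
17 | (4R,5R,6S,9S,10R)-6-(tert-butyldimethylsilyloxy)-12-chloro-18-(trimethylsilyloxy)-13,14,15,16-tetranorlabd-8(17)-ene | C=C1C[C@H](O[Si](C)(C)C(C)(C)C)[C@H]2[C@](C)(CO[Si](C)(C)C)CCC[C@]2(C)[C@H]1CCCl | intermediate
18 | (4R,5R,6S,9S,10R)-6-(tert-butyldimethylsilyloxy)-12-chloro-13,14,15,16-tetranorlabd-8(17)-en-18-ol | C=C1C[C@H](O[Si](C)(C)C(C)(C)C)[C@H]2[C@](C)(CO)CCC[C@]2(C)[C@H]1CCCl | intermediate
19 | (4R,5R,6S,9S,10R)-6-(tert-butyldimethylsilyloxy)-12-chloro-13,14,15,16-tetranorlabd-8(17)-en-18-yl benzoate | C=C1C[C@H](O[Si](C)(C)C(C)(C)C)[C@H]2[C@](C)(COC(=O)c3ccccc3)CCC[C@]2(C)[C@H]1CCCl | intermediate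
20 | (4R,5R,6S,9S,10R)-6-(tert-butyldimethylsilyloxy)-12-iodo-13,14,15,16-tetranorlabd-8(17)-en-18-yl benzoate | C=C1C[C@H](O[Si](C)(C)C(C)(C)C)[C@H]2[C@](C)(COC(=O)c3ccccc3)CCC[C@]2(C)[C@H]1CCI | intermediate
21 | but-2-ynoic acid | CC#CC(=O)O | starting material
22 | (2Z)-3-iodobut-2-enoic acid | C/C(I)=C/C(=O)O | intermediate
23 | 2-(trimethylsilyl)ethyl (2Z)-3-iodobut-2-enoate | C/C(I)=C/C(=O)OCC[Si](C)(C)C | intermediate
24 | [(4R,5R,6S,9S,10R)-18-(benzoyloxy)-6-(tert-butyldimethylsilyloxy)-13,14,15,16-tetranorlabd-8(17)-en-12-yl]zinc iodide | C=C1C[C@H](O[Si](C)(C)C(C)(C)C)[C@H]2[C@](C)(COC(=O)c3ccccc3)CCC[C@]2(C)[C@H]1CC[Zn]I | intermediate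
25 | 2-(trimethylsilyl)ethyl (13Z)-18-(benzoyloxy)-6α-(tert-butyldimethylsilyloxy)labda-8(17),13-dien-15-oate (4R,5R,6S,9S,10R) | C=C1C[C@H](O[Si](C)(C)C(C)(C)C)[C@H]2[C@](C)(COC(=O)c3ccccc3)CCC[C@]2(C)[C@H]1CC/C(C)=C\C(=O)OCC[Si](C)(C)C | intermediate
26 | (13Z)-18-(benzoyloxy)-6α-hydroxylabda-8(17),13-dien-15-oic acid (4R,5R,6S,9S,10R) | C=C1C[C@H](O)[C@H]2[C@](C)(COC(=O)c3ccccc3)CCC[C@]2(C)[C@H]1CC/C(C)=C\C(=O)O | target

**Count and risks**

Total step count: 18. Longest linear sequence: 15 steps (from 4: steps 2–14, 17, 18).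

The three steps most likely to fail:

Step 12. The first radical C–C bond formation may occur mainly on the alkene face anti to the silyloxy group (Felkin-type attack), so the cascade would give the bicycle with the wrong sense relative to C6. Fallback, from 12 back to 19: enone 12 is reduced with the enantiomeric oxazaborolidine ((S)-Me-CBS, catecholborane) to the (6R)-alcohol F1. This is carried through the same three operations: silylation to silyl ether F2, Wacker oxidation to methyl ketone F3 and sulfonium-ylide epoxidation to oxirane F4. The same Cp2TiCl-catalysed cyclisation, in which anti attack is now productive, should give, through trimethylsilyl ether F5, the 6β-silyloxy bicyclic alcohol F6 with the correct configuration at C4, C5, C9 and C10. Benzoylation should give benzoate F7, desilylation with HF·pyridine the 6β-alcohol F8 and Dess–Martin oxidation the 6-ketone F9. Reduction under thermodynamic control with SmI2 and H2O in THF should give the equatorial 6α-alcohol F10, and TBSOTf/2,6-lutidine returns to 19.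

Step 8. Enantioselectivity may be low, because the two ketone substituents (a trisubstituted alkenyl group and an allylic CH2 group) differ little in size. Fallback, from 1 and 10 back to 13: hept-1-en-6-yne 1 is deprotonated with n-BuLi in THF at −78 °C to lithium hept-6-en-1-yn-1-ide F11, which is added to aldehyde 10 to give, after aqueous NH4Cl work-up, the racemic propargylic alcohol F12. This is oxidised with Dess–Martin periodinane to ynone F13. Noyori transfer hydrogenation with RuCl(p-cymene)[(S,S)-TsDPEN] in 2-propanol at rt should give the (S)-propargylic alcohol F14, alkynyl alkyl ketones being the best substrate class for this catalyst. Trans-hydroalumination with NaAlH2(OCH2CH2OCH3)2 followed by iodine should give the (Z)-iodoalkenol F15, and Me2CuLi replaces iodine by methyl with retention to give 13.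

Step 18. Under fluoride the liberated C6 alkoxide may attack the neighbouring C18 benzoate (acyl migration or loss), and removal of the hindered C6 silyl ether may be slow. Fallback, from 24 back to 26: zinc reagent 24 is coupled instead with commercial methyl (2Z)-3-iodobut-2-enoate (Pd(PPh3)4, THF) to give methyl ester F16. Me3SnOH in 1,2-dichloroethane at 80 °C should cleave the methyl ester in the presence of the hindered neopentyl benzoate to give the silyl-protected acid F17. The silyl ether is then removed under acidic, non-migrating conditions with HF·pyridine in THF to give 26.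

**Further compounds**

F1 | step 12 | (3E,6R,7E)-1-chloro-4,8-dimethyltrideca-3,7,12-trien-6-ol | C=CCCC/C(C)=C/[C@H](O)C/C(C)=C/CCCl
F2 | step 12 | tert-butyl{[(3E,6R,7E)-1-chloro-4,8-dimethyltrideca-3,7,12-trien-6-yl]oxy}dimethylsilane | C=CCCC/C(C)=C/[C@H](O[Si](C)(C)C(C)(C)C)C/C(C)=C/CCCl
F3 | step 12 | (6E,8R,10E)-8-(tert-butyldimethylsilyloxy)-13-chloro-6,10-dimethyltrideca-6,10-dien-2-one | CC(=O)CCC/C(C)=C/[C@H](O[Si](C)(C)C(C)(C)C)C/C(C)=C/CCCl
F4 | step 12 | 2-[(4E,6R,8E)-6-(tert-butyldimethylsilyloxy)-11-chloro-4,8-dimethylundeca-4,8-dien-1-yl]-2-methyloxirane (both epimers at the oxirane carbon) | CC1(CCC/C(C)=C/[C@H](O[Si](C)(C)C(C)(C)C)C/C(C)=C/CCCl)CO1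
F5 | step 12 | (4R,5R,6R,9S,10R)-6-(tert-butyldimethylsilyloxy)-12-chloro-18-(trimethylsilyloxy)-13,14,15,16-tetranorlabd-8(17)-ene | C=C1C[C@@H](O[Si](C)(C)C(C)(C)C)[C@H]2[C@](C)(CO[Si](C)(C)C)CCC[C@]2(C)[C@H]1CCCl
F6 | step 12 | (4R,5R,6R,9S,10R)-6-(tert-butyldimethylsilyloxy)-12-chloro-13,14,15,16-tetranorlabd-8(17)-en-18-ol | C=C1C[C@@H](O[Si](C)(C)C(C)(C)C)[C@H]2[C@](C)(CO)CCC[C@]2(C)[C@H]1CCCl
F7 | step 12 | (4R,5R,6R,9S,10R)-6-(tert-butyldimethylsilyloxy)-12-chloro-13,14,15,16-tetranorlabd-8(17)-en-18-yl benzoate | C=C1C[C@@H](O[Si](C)(C)C(C)(C)C)[C@H]2[C@](C)(COC(=O)c3ccccc3)CCC[C@]2(C)[C@H]1CCCl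
F8 | step 12 | (4R,5R,6R,9S,10R)-12-chloro-6-hydroxy-13,14,15,16-tetranorlabd-8(17)-en-18-yl benzoate | C=C1C[C@@H](O)[C@H]2[C@](C)(COC(=O)c3ccccc3)CCC[C@]2(C)[C@H]1CCCl
F9 | step 12 | (4R,5R,9S,10R)-12-chloro-6-oxo-13,14,15,16-tetranorlabd-8(17)-en-18-yl benzoate | C=C1CC(=O)[C@H]2[C@](C)(COC(=O)c3ccccc3)CCC[C@]2(C)[C@H]1CCCl
F10 | step 12 | (4R,5R,6S,9S,10R)-12-chloro-6-hydroxy-13,14,15,16-tetranorlabd-8(17)-en-18-yl benzoate | C=C1C[C@H](O)[C@H]2[C@](C)(COC(=O)c3ccccc3)CCC[C@]2(C)[C@H]1CCCl
F11 | step 8 | lithium hept-6-en-1-yn-1-ide | [Li]C#CCCCC=C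
F12 | step 8 | rac-(3E)-1-chloro-4-methyltrideca-3,12-dien-7-yn-6-ol | C=CCCCC#CC(O)C/C(C)=C/CCCl
F13 | step 8 | (3E)-1-chloro-4-methyltrideca-3,12-dien-7-yn-6-one | C=CCCCC#CC(=O)C/C(C)=C/CCCl
F14 | step 8 | (3E,6S)-1-chloro-4-methyltrideca-3,12-dien-7-yn-6-ol | C=CCCCC#C[C@@H](O)C/C(C)=C/CCCl
F15 | step 8 | (3E,6S,7Z)-1-chloro-8-iodo-4-methyltrideca-3,7,12-trien-6-ol | C=CCCC/C(I)=C/[C@@H](O)C/C(C)=C/CCCl
F16 | step 18 | methyl (13Z)-18-(benzoyloxy)-6α-(tert-butyldimethylsilyloxy)labda-8(17),13-dien-15-oate | C=C1C[C@H](O[Si](C)(C)C(C)(C)C)[C@H]2[C@](C)(COC(=O)c3ccccc3)CCC[C@]2(C)[C@H]1CC/C(C)=C\C(=O)OC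
F17 | step 18 | (13Z)-18-(benzoyloxy)-6α-(tert-butyldimethylsilyloxy)labda-8(17),13-dien-15-oic acid | C=C1C[C@H](O[Si](C)(C)C(C)(C)C)[C@H]2[C@](C)(COC(=O)c3ccccc3)CCC[C@]2(C)[C@H]1CC/C(C)=C\C(=O)O
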